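## The problem

The target **27** is a meroterpenoid. A 7-epi-eudesma-5,11-diene (ring A: C5–C10, with the C5=C6 bond and the isopropenyl group on C7; ring B: C1–C5 and C10) is joined through a methylene carbon (C16, on C1) to a hexasubstituted phloroglucinol that carries a formyl and a 3-methylbutanoyl group. The decalin has four stereocentres: quaternary C10 (β-methyl, C14), its neighbour C1 (β-arylmethyl), allylic C4 (β-methyl, C15) and doubly allylic C7 (α-isopropenyl). C7 can be bought with (S)-carvone and can control C10 through axial C–C bond formation on a cyclohexanone enol derivative. C1 has no acidifying neighbour in the target, so it must be fixed relative to C10 in the event that joins the two carbons. C4 is too remote from C7 for direct control, but it can be set by hydrogen transfer from C6, whose configuration C7 and C10 do control. The C7–H bond lies between two alkenes, so acid can move either double bond into conjugation or start cation–olefin and phenol–olefin cyclisations; catalytic hydrogenation and dissolving metals are excluded. The formyl acylphloroglucinol with free phenols is acidic, chelating and oxidisable and should be released last, and its ether precursor is itself a π-nucleophile. The enabling feature is ring B (C10–C1–C2–C3–C4–C5): with an oxygen written on C3 and the double bond at C4=C5, C5 and C3 are the carbonyls of a 1,5-diketone, so C1–C10 is a Michael bond and C4–C5 an aldol bond, with C16 and its arene riding on the enone β-carbon. The price is that the C3 oxygen must later be removed and the double bond moved to C5=C6 with creation of C4.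

## Retrosynthesis

**27 ⇒ 26.** The three phenolic O–H bonds are traced back to O–CH3 bonds. Methyl ethers are the only phenol protection that should survive a titanium Lewis acid, hydroxide, peracid, hydride, tin radicals and alkyllithiums, and they direct ring metalation. In **26** every methoxy group is ortho or para to both carbonyl groups, so the forward step can be a nucleophilic demethylation without acid. The precursor is no simpler in skeleton, but it is stable and non-chelating.

**26 ⇒ 25 ⇒ 23 ⇒ 20.** The two aryl–carbonyl bonds are cut. Each free ring position of **20** lies between two methoxy groups, so both bonds can be made by ring lithiation. Electrophilic acylation and formylation under Lewis acids would endanger the isopropenyl group and the C5=C6 bond. Because a ketone cannot be present during the second lithiation, the acyl group enters as carbinol **23** (from aldehyde **21**), the formyl group second (**25**), and one oxidation gives **26**. The two ring positions of **20** are equivalent, so only mono-metalation is asked of the forward reaction.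

**20 ⇒ 19 ⇒ 18.** An oxygen is added back on C3 to connect the target with carbonyl chemistry. The C3–H bond is traced to the xanthate **19** of alcohol **18**. Radical deoxygenation is neutral, spares both alkenes and does not touch the allylic centre C4.

**18 ⇒ 15 ⇒ 14.** The C4–H bond and the C5=C6 double bond are traced to a C6–N bond and a C4=C5 double bond (retro-ene logic, through diazene **17** and alcohol **16**). The neighbouring option is kinetic protonation of a dienolate at C4, which relies on intermolecular face selection. The diazene delivers hydrogen to the face that holds the C–N bond. The C3 carbonyl of **15** is reduced before the diazene is released, so the new centre C4 is never α to a ketone. The forward sequence needs a 6β-hydroxyl in **14**, which a substitution with inversion turns into the 6α-nitrogen of **15**.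

**14 ⇒ 13 ⇒ 12.** The C6–O bond is cut. Enone **12** has hydrogen at only one γ-position (C6), and its extended silyl dienol ether **13** can be oxidised there by a peracid. The forward step must attack C6 rather than C4 and must come from the β face.

**12 ⇒ 3 + 9.** This is the key cut: C4=C5 (aldol condensation) and C1–C10 (Michael addition). Cutting C1–C16 instead, by conjugate addition of an arylmethyl metal to a cross-conjugated dienone, would bring the group in anti to C14 and give the wrong C1 epimer. The chosen cut turns a bicyclic ketone with three stereocentres into the monocyclic chiral-pool enol ether **3** and the achiral enone **9**. The forward step must form a bond between a fully substituted carbon and a β-branched enone carbon, axially on **3**, with defined topicity at C1 and without base until the bond exists.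

**3 ⇒ 1; 9 ⇒ 7 + 8; 7 ⇒ 4 + 5.** Conjugate hydride addition to **1** and O-silylation of enolate **2** give **3** as a single regioisomer. Enone **9** is cut at its double bond into allylarene **7** and vinyl ketone **8** (cross-metathesis). This avoids an enolisable arylacetaldehyde and an ozonolysis next to an electron-rich ring. **7** comes from **4** and **5** through aryllithium **6**.

## Roads not taken

**Alternative 1:** The cut is in the aromatic ring, at the bond between the acyl-bearing carbon and a neighbouring C–OH carbon, so the arene is the last ring made. A 4-hydroxy-2-pyrone **A1**, with the terpenylmethyl group on C3 and a 4-methyl-2-oxopentyl chain on C6, would be opened by a magnesium alkoxide in methanol to the 3,5,7-triketo ester **A2**. Its C6 carbanion closes onto the ester carbonyl and aromatises to **A3**, the target without the formyl group.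
- Merits: the phloroglucinol appears with free hydroxyls and the acyl group in an unambiguous position. No protecting groups and no triple demethylation are needed, which is better than the chosen plan's four arene steps and harsh last step.
- Weak points: the key step builds nothing of the decalin. **A1** must already hold C1, C4, C7, C10 and both alkenes, so the hard part is only postponed and must be solved with a pyrone side chain that would not tolerate Lewis acids, hydrides or organolithiums. The chain of **A2** can also close by aldol modes. The formyl group must still be put onto the free, alkene-bearing phenol **A3** by an electrophilic formylation.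
- Comparison: the chosen plan sets against the milder phenol release a key step that makes ring B and both contiguous stereocentres at once from bought materials, with the arene as an inert passenger until the last four steps.

**Alternative 2:** The cut is C1–C16 on a finished decalin, with a temporary C2–C16 bond. Dienol **A4** (from **3** and **8** by annulation, dehydrogenation and 1,2-reduction) would be cyclopropanated by a zinc carbenoid across C1=C2 under direction of the C3 hydroxyl to give **A5**. Oxidation to cyclopropyl ketone **A6** and homoconjugate opening of C2–C16 by an aryl metal would arrive at **12**.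
- Merits: C1 is set by intramolecular delivery syn to a hydroxyl. This is arguably a more secure basis for C1 than an open transition state, and the annulation it needs uses the unhindered ketone **8**.
- Weak points: **A4** has three alkenes, and the more electron-rich tetrasubstituted C4=C5 bond is also allylic to the directing hydroxyl, so site selectivity is not assured. The opening of **A6** needs a di-ortho-substituted aryl nucleophile to attack a hindered cyclopropane carbon and to break C2–C16 only. About six steps are needed to reach **12**.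
- Comparison: the chosen plan gives up the directed delivery but reaches **12** in one operation that also brings in the arene. It relies on enone geometry and on close precedent for the cis outcome.

**Alternative 3:** Four ring bonds are cut (C1–C2, C3–C4, C9–C10, C7–C8). Acyclic cross-conjugated triene **A7** would add acrolein **A8** under a chiral secondary-amine salt across its C1=C10–C5=C4 diene, and the new C10=C5–C6=C7 diene would add phenyl vinyl sulfone **A9** in the same pot to give **A10**.
- Merits: this is the most convergent road. The C5=C6 bond and C4 arise directly, with no transposition, which is better than the five steps the chosen plan spends on C3, C4 and C6. No chiral pool is needed.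
- Weak points: **A7** has three trisubstituted alkenes of defined geometry. The first diene is fully substituted at its inner carbons and reluctant to become s-cis. The quaternary centre C10 must form in the second cycloaddition with a weak dienophile. Site and regioselectivity between the two dienes, and the C7/C10 relationship, are not obviously controllable. The formyl group on C2, the sulfonyl group on C8 and the pivalate must then be removed or converted into the isopropenyl group, which gives back the saved steps.
- Comparison: the chosen plan is longer after its key step, but each stereocentre is tied either to carvone or to a substrate-controlled event of a known type, and nothing auxiliary has to be excised from the carbocycle.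

Key step: step 4

**Remarks.** Eudesmane numbering is used: decalin C1–C10, isopropenyl C11–C13, C14 on C10, C15 on C4, C16 the benzylic methylene on C1. β is the face of C14. "7-epi" means 7α-isopropenyl (7βH) with 10β-CH3, and "4αH" means 4β-CH3. The carbinol carbons C3 (in 16–19) and the benzylic carbinol (in 23–25) are removed or oxidised later; their configuration is left open and both epimers are carried on.

## Route

Step 1
Reactants: 1 (S)-(+)-carvone
Product: 3 (S)-trimethyl{[2-methyl-5-(prop-1-en-2-yl)cyclohex-1-en-1-yl]oxy}silane, via lithium enolate 2 (not isolated)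
Conditions: LiBH(s-Bu)3, THF, −78 °C; then Me3SiCl, Et3N, −78 → 0 °C
Reagents that add atoms: chlorotrimethylsilane, C[Si](C)(C)Cl
Why: Conjugate (1,4) hydride reduction of the β-unsubstituted cyclohexenone by the hindered trialkylborohydride gives one enolate regioisomer, and O-silylation should fix it as the tetrasubstituted enol ether; the stereocentre of carvone is not touched.

Step 2
Reactants: 4 1,3,5-trimethoxybenzene; 5 allyl bromide
Product: 7 2-allyl-1,3,5-trimethoxybenzene, via aryllithium 6 (not isolated)
Conditions: n-BuLi, THF, 0 → 23 °C; then 5, −78 → 23 °C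
Reagents that add atoms: none
Why: Directed ortho-metalation (every ring position lies between two methoxy groups) followed by allylation of the aryllithium; SN2 and SN2' attack on allyl bromide give the same product.

Step 3
Reactants: 7 2-allyl-1,3,5-trimethoxybenzene; 8 pent-1-en-3-one
Product: 9 (E)-6-(2,4,6-trimethoxyphenyl)hex-4-en-3-one
Conditions: second-generation Hoveyda–Grubbs catalyst (H2IMes)Cl2Ru=CH(C6H4-2-O-i-Pr) (3 mol %), 8 (3 equiv), CH2Cl2, 40 °C
Reagents that add atoms: none
Why: Olefin cross-metathesis of a terminal allylarene with an electron-poor vinyl ketone should favour the cross product and the (E)-enone; no base is present, so the benzylic enone should not move into conjugation with the ring.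

Step 4
Reactants: 3 (S)-trimethyl{[2-methyl-5-(prop-1-en-2-yl)cyclohex-1-en-1-yl]oxy}silane; 9 (E)-6-(2,4,6-trimethoxyphenyl)hex-4-en-3-one
Product: 12 1β-(2,4,6-trimethoxybenzyl)-7-epi-eudesma-4,11-dien-3-one, via 1,5-diketone 10 (not isolated), via ketol 11 (not isolated)
Conditions: TiCl4, CH2Cl2, −78 °C; aq. K2CO3, solvent exchange; then KOH, MeOH, 23 → 50 °C
Reagents that add atoms: none
Why: TiCl4 activates the carbonyl of 9 and the fully substituted enol ether carbon of 3 (C10) adds to the β-carbon (C1) in a Mukaiyama–Michael reaction; after hydrolytic work-up, KOH forms the C4 enolate of the ethyl ketone in 10, which adds to the ring carbonyl C5 (ketol 11) and loses water by E1cB to give the tetrasubstituted enone 12. The closest known reaction type is the silyl enol ether variant of the Robinson annulation with β-substituted enones, which sets a quaternary centre next to a cis secondary one in octalones. Ring B closes in the 6-(enolendo)-exo-trig mode; the competing aldol from C6 onto C3 gives a bridged ketol that cannot dehydrate and should revert. C10 is controlled by C7: the half-chair enol ether with the isopropenyl group pseudoequatorial is attacked axially, so the new C1–C10 bond is cis to the isopropenyl group and C14 is trans to it. C1 is controlled by the (E)-geometry of 9 in an open, synclinal transition state, in which the hydrogen on C1 lies over the ring, the arylmethyl group points outward and the titanium-bound carbonyl arm is gauche to the silyloxy-bearing carbon; this places the arylmethyl group cis to C14 on ring B. The step needs regioselectivity (secured by the single enol ether regioisomer 3, which does not equilibrate under Lewis acid), chemoselectivity for the enol ether over the trimethoxyphenyl ring (the enol ether is the stronger π-nucleophile at −78 °C) and an intact benzylic enone (no base is present until C1–C10 exists).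

Step 5
Reactants: 12 1β-(2,4,6-trimethoxybenzyl)-7-epi-eudesma-4,11-dien-3-one
Product: 13 3-(triethylsilyloxy)-1β-(2,4,6-trimethoxybenzyl)-7-epi-eudesma-3,5,11-triene
Conditions: Et3SiOTf, Et3N, CH2Cl2, 0 → 23 °C
Reagents that add atoms: triethylsilyl trifluoromethanesulfonate, CC[Si](CC)(CC)OS(=O)(=O)C(F)(F)F
Why: Soft enolisation with silyl triflate and amine should give the extended (heteroannular) silyl dienol ether, the thermodynamically preferred isomer; C6 is the only γ-position that carries hydrogen.

Step 6
Reactants: 13 3-(triethylsilyloxy)-1β-(2,4,6-trimethoxybenzyl)-7-epi-eudesma-3,5,11-triene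
Product: 14 6β-hydroxy-1β-(2,4,6-trimethoxybenzyl)-7-epi-eudesma-4,11-dien-3-one
Conditions: mCPBA (1.05 equiv), NaHCO3, CH2Cl2, −20 °C; aq. Na2S2O3/NaHCO3 work-up
Reagents that add atoms: 3-chloroperoxybenzoic acid, OOC(=O)c1cccc(Cl)c1
Why: Vinylogous Rubottom oxidation: the peracid epoxidises the distal C5=C6 bond of the dienol ether far faster than the isopropenyl group, and the silyloxy group opens the epoxide to the γ-hydroxy enone. Attack should come from the β face, which is the stereoelectronically preferred pseudoaxial direction at C6 and is opposite the pseudoaxial isopropenyl group on C7; the C4 methyl group disfavours the competing attack at C4.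

Step 7
Reactants: 14 6β-hydroxy-1β-(2,4,6-trimethoxybenzyl)-7-epi-eudesma-4,11-dien-3-one
Product: 15 6α-[2-isopropylidene-1-(2-nitrophenylsulfonyl)hydrazinyl]-1β-(2,4,6-trimethoxybenzyl)-7-epi-eudesma-4,11-dien-3-one
Conditions: N-isopropylidene-N'-(2-nitrobenzenesulfonyl)hydrazine (IPNBSH), PPh3, diethyl azodicarboxylate, THF, 0 → 23 °C
Reagents that add atoms: N-isopropylidene-N'-(2-nitrobenzenesulfonyl)hydrazine, CC(C)=NNS(=O)(=O)c1ccccc1[N+](=O)[O-]
Why: Mitsunobu reaction: the acidic N–H of the sulfonyl hydrazone displaces the activated 6β-oxygen by SN2 with inversion, which places nitrogen on the α face of C6; the isopropylidene group keeps the reagent from condensing with the C3 ketone and makes 15 isolable.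

Step 8
Reactants: 15 6α-[2-isopropylidene-1-(2-nitrophenylsulfonyl)hydrazinyl]-1β-(2,4,6-trimethoxybenzyl)-7-epi-eudesma-4,11-dien-3-one
Product: 18 1β-(2,4,6-trimethoxybenzyl)-4αH-7-epi-eudesma-5,11-dien-3-ol, via allylic alcohol 16 (not isolated), via allylic diazene 17 (not isolated)
Conditions: NaBH4, CeCl3·7H2O, MeOH, −40 °C; then CF3CH2OH–H2O (1:1), 23 °C
Reagents that add atoms: none
Why: Luche reduction removes the C3 carbonyl first (16, both epimers), so C4 is never stereogenic next to a ketone; solvolysis of the hydrazone and loss of 2-nitrobenzenesulfinic acid then give diazene 17, whose retro-ene loss of N2 (allylic diazene rearrangement) transfers hydrogen suprafacially from nitrogen to C4 and shifts the double bond to C5=C6. Because nitrogen is on the α face of C6, hydrogen should arrive on the α face of C4, which makes the C4 methyl group β.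

Step 9
Reactants: 18 1β-(2,4,6-trimethoxybenzyl)-4αH-7-epi-eudesma-5,11-dien-3-ol
Product: 19 O-[1β-(2,4,6-trimethoxybenzyl)-4αH-7-epi-eudesma-5,11-dien-3-yl] S-methyl dithiocarbonate
Conditions: NaH, CS2, MeI, imidazole (cat.), THF, 0 → 23 °C
Reagents that add atoms: carbon disulfide, S=C=S; iodomethane, CI
Why: Xanthate formation from the secondary alkoxide, the first stage of the Barton–McCombie deoxygenation; both C3 epimers converge in the next step.

Step 10
Reactants: 19 O-[1β-(2,4,6-trimethoxybenzyl)-4αH-7-epi-eudesma-5,11-dien-3-yl] S-methyl dithiocarbonate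
Product: 20 1β-(2,4,6-trimethoxybenzyl)-4αH-7-epi-eudesma-5,11-diene
Conditions: Bu3SnH, AIBN (cat.), toluene, 100 °C
Reagents that add atoms: none
Why: Barton–McCombie radical deoxygenation: the stannyl radical adds to C=S, the C3–O bond fragments and the secondary radical takes hydrogen from Bu3SnH; the neutral conditions should leave both alkenes and the centres C4 and C7 untouched.

Step 11
Reactants: 20 1β-(2,4,6-trimethoxybenzyl)-4αH-7-epi-eudesma-5,11-diene; 21 3-methylbutanal
Product: 23 1-{2,4,6-trimethoxy-3-[(4αH-7-epi-eudesma-5,11-dien-1β-yl)methyl]phenyl}-3-methylbutan-1-ol, via aryllithium 22 (not isolated)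
Conditions: n-BuLi (1.1 equiv), THF, 0 °C; then 21, −78 °C
Reagents that add atoms: none
Why: Directed ortho-metalation at a ring position between two methoxy groups (the two free positions are equivalent by rotation about the aryl–C16 bond), then 1,2-addition to the aldehyde; the carbinol configuration is irrelevant.

Step 12
Reactants: 23 1-{2,4,6-trimethoxy-3-[(4αH-7-epi-eudesma-5,11-dien-1β-yl)methyl]phenyl}-3-methylbutan-1-ol
Product: 25 3-(1-hydroxy-3-methylbutyl)-2,4,6-trimethoxy-5-[(4αH-7-epi-eudesma-5,11-dien-1β-yl)methyl]benzaldehyde, via dilithio species 24 (not isolated)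
Conditions: n-BuLi (2.3 equiv), THF, 0 °C; then DMF, −78 → 0 °C
Reagents that add atoms: N,N-dimethylformamide, CN(C)C=O
Why: The alkoxide forms first; the second equivalent should lithiate the last free ring position, again between two methoxy groups, and the formamide formylates the aryllithium (directed ortho-metalation and formylation).

Step 13
Reactants: 25 3-(1-hydroxy-3-methylbutyl)-2,4,6-trimethoxy-5-[(4αH-7-epi-eudesma-5,11-dien-1β-yl)methyl]benzaldehyde
Product: 26 2,4,6-trimethoxy-3-(3-methylbutanoyl)-5-[(4αH-7-epi-eudesma-5,11-dien-1β-yl)methyl]benzaldehyde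
Conditions: Dess–Martin periodinane, NaHCO3, CH2Cl2, 23 °C
Reagents that add atoms: none
Why: Dess–Martin oxidation of the benzylic secondary alcohol under buffered conditions; the aldehyde, the alkenes and the ethers should be inert.

Step 14
Reactants: 26 2,4,6-trimethoxy-3-(3-methylbutanoyl)-5-[(4αH-7-epi-eudesma-5,11-dien-1β-yl)methyl]benzaldehyde
Product: 27 2,4,6-trihydroxy-3-(3-methylbutanoyl)-5-{[(1S,4S,7S,10S)-7-epi-eudesma-5,11-dien-1-yl]methyl}benzaldehyde
Conditions: NaSEt, DMF, 110 °C; then aq. HCl (pH 3), 0 °C
Reagents that add atoms: none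
Why: SN2 demethylation by thiolate: each methoxy group is ortho or para to both carbonyl groups, so each phenoxide is a stabilised leaving group. No acid is present until the cold work-up, so the isopropenyl group, the C5=C6 bond and the allylic centres C4 and C7 are not exposed to cation chemistry.

## Compound list

1 | (S)-(+)-carvone, (5S)-2-methyl-5-(prop-1-en-2-yl)cyclohex-2-en-1-one | C=C(C)[C@@H]1CC(=O)C(C)=CC1 | starting material
2 | lithium (S)-2-methyl-5-(prop-1-en-2-yl)cyclohex-1-en-1-olate | C=C(C)[C@@H]1CC(O[Li])=C(C)CC1 | intermediate
3 | (S)-trimethyl{[2-methyl-5-(prop-1-en-2-yl)cyclohex-1-en-1-yl]oxy}silane | C=C(C)[C@@H]1CC(O[Si](C)(C)C)=C(C)CC1 | intermediate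
4 | 1,3,5-trimethoxybenzene | COc1cc(OC)cc(OC)c1 | starting material
5 | allyl bromide (3-bromoprop-1-ene) | C=CCBr | starting material
6 | (2,4,6-trimethoxyphenyl)lithium | [Li]c1c(OC)cc(OC)cc1OC | intermediate
7 | 2-allyl-1,3,5-trimethoxybenzene | C=CCc1c(OC)cc(OC)cc1OC | intermediate
8 | pent-1-en-3-one (ethyl vinyl ketone) | C=CC(=O)CC | starting material
9 | (E)-6-(2,4,6-trimethoxyphenyl)hex-4-en-3-one | CCC(=O)/C=C/Cc1c(OC)cc(OC)cc1OC | intermediate
10 | (2S,5S)-2-methyl-2-[(2R)-4-oxo-1-(2,4,6-trimethoxyphenyl)hexan-2-yl]-5-(prop-1-en-2-yl)cyclohexan-1-one | C=C(C)[C@@H]1CC(=O)[C@](C)([C@H](Cc2c(OC)cc(OC)cc2OC)CC(=O)CC)CC1 | intermediate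
11 | 5-hydroxy-1β-(2,4,6-trimethoxybenzyl)-7-epi-eudesm-11-en-3-one (C4 and C5 unassigned) | C=C(C)[C@@H]1CC2(O)C(C)C(=O)C[C@@H](Cc3c(OC)cc(OC)cc3OC)[C@]2(C)CC1 | intermediate
12 | (1R,7S,10S)-1β-(2,4,6-trimethoxybenzyl)-7-epi-eudesma-4,11-dien-3-one | C=C(C)[C@@H]1CC2=C(C)C(=O)C[C@@H](Cc3c(OC)cc(OC)cc3OC)[C@]2(C)CC1 | intermediate
13 | 3-(triethylsilyloxy)-1β-(2,4,6-trimethoxybenzyl)-7-epi-eudesma-3,5,11-triene | C=C(C)[C@@H]1C=C2C(C)=C(O[Si](CC)(CC)CC)C[C@@H](Cc3c(OC)cc(OC)cc3OC)[C@]2(C)CC1 | intermediate
14 | 6β-hydroxy-1β-(2,4,6-trimethoxybenzyl)-7-epi-eudesma-4,11-dien-3-one | C=C(C)[C@@H]1[C@@H](O)C2=C(C)C(=O)C[C@@H](Cc3c(OC)cc(OC)cc3OC)[C@]2(C)CC1 | intermediate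
15 | 6α-[2-isopropylidene-1-(2-nitrophenylsulfonyl)hydrazinyl]-1β-(2,4,6-trimethoxybenzyl)-7-epi-eudesma-4,11-dien-3-one | C=C(C)[C@@H]1[C@H](N(N=C(C)C)S(=O)(=O)c4ccccc4[N+](=O)[O-])C2=C(C)C(=O)C[C@@H](Cc3c(OC)cc(OC)cc3OC)[C@]2(C)CC1 | intermediate
16 | 6α-[2-isopropylidene-1-(2-nitrophenylsulfonyl)hydrazinyl]-1β-(2,4,6-trimethoxybenzyl)-7-epi-eudesma-4,11-dien-3-ol (C3 epimers) | C=C(C)[C@@H]1[C@H](N(N=C(C)C)S(=O)(=O)c4ccccc4[N+](=O)[O-])C2=C(C)C(O)C[C@@H](Cc3c(OC)cc(OC)cc3OC)[C@]2(C)CC1 | intermediate
17 | 6α-diazenyl-1β-(2,4,6-trimethoxybenzyl)-7-epi-eudesma-4,11-dien-3-ol (C3 epimers) | C=C(C)[C@@H]1[C@H](N=N)C2=C(C)C(O)C[C@@H](Cc3c(OC)cc(OC)cc3OC)[C@]2(C)CC1 | intermediate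
18 | 1β-(2,4,6-trimethoxybenzyl)-4αH-7-epi-eudesma-5,11-dien-3-ol (4β-methyl; C3 epimers) | C=C(C)[C@@H]1C=C2[C@@H](C)C(O)C[C@@H](Cc3c(OC)cc(OC)cc3OC)[C@]2(C)CC1 | intermediate
19 | O-[1β-(2,4,6-trimethoxybenzyl)-4αH-7-epi-eudesma-5,11-dien-3-yl] S-methyl dithiocarbonate (C3 epimers) | C=C(C)[C@@H]1C=C2[C@@H](C)C(OC(=S)SC)C[C@@H](Cc3c(OC)cc(OC)cc3OC)[C@]2(C)CC1 | intermediate
20 | (1S,4S,7S,10S)-1β-(2,4,6-trimethoxybenzyl)-4αH-7-epi-eudesma-5,11-diene | C=C(C)[C@@H]1C=C2[C@@H](C)CC[C@@H](Cc3c(OC)cc(OC)cc3OC)[C@]2(C)CC1 | intermediate
21 | 3-methylbutanal (isovaleraldehyde) | CC(C)CC=O | starting material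
22 | {2,4,6-trimethoxy-3-[(4αH-7-epi-eudesma-5,11-dien-1β-yl)methyl]phenyl}lithium | C=C(C)[C@@H]1C=C2[C@@H](C)CC[C@@H](Cc3c(OC)cc(OC)c([Li])c3OC)[C@]2(C)CC1 | intermediate
23 | 1-{2,4,6-trimethoxy-3-[(4αH-7-epi-eudesma-5,11-dien-1β-yl)methyl]phenyl}-3-methylbutan-1-ol (carbinol epimers) | C=C(C)[C@@H]1C=C2[C@@H](C)CC[C@@H](Cc3c(OC)cc(OC)c(C(O)CC(C)C)c3OC)[C@]2(C)CC1 | intermediate
24 | lithium 1-{3-lithio-2,4,6-trimethoxy-5-[(4αH-7-epi-eudesma-5,11-dien-1β-yl)methyl]phenyl}-3-methylbutan-1-olate | C=C(C)[C@@H]1C=C2[C@@H](C)CC[C@@H](Cc3c(OC)c([Li])c(OC)c(C(O[Li])CC(C)C)c3OC)[C@]2(C)CC1 | intermediate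
25 | 3-(1-hydroxy-3-methylbutyl)-2,4,6-trimethoxy-5-[(4αH-7-epi-eudesma-5,11-dien-1β-yl)methyl]benzaldehyde (carbinol epimers) | C=C(C)[C@@H]1C=C2[C@@H](C)CC[C@@H](Cc3c(OC)c(C=O)c(OC)c(C(O)CC(C)C)c3OC)[C@]2(C)CC1 | intermediate
26 | 2,4,6-trimethoxy-3-(3-methylbutanoyl)-5-[(4αH-7-epi-eudesma-5,11-dien-1β-yl)methyl]benzaldehyde | C=C(C)[C@@H]1C=C2[C@@H](C)CC[C@@H](Cc3c(OC)c(C=O)c(OC)c(C(=O)CC(C)C)c3OC)[C@]2(C)CC1 | intermediate
27 | 2,4,6-trihydroxy-3-(3-methylbutanoyl)-5-{[(1S,4S,7S,10S)-7-epi-eudesma-5,11-dien-1-yl]methyl}benzaldehyde (CNP0564915.1) | C=C(C)[C@@H]1C=C2[C@@H](C)CC[C@@H](Cc3c(O)c(C=O)c(O)c(C(=O)CC(C)C)c3O)[C@]2(C)CC1 | target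

## Step count and least certain steps

Total: 14 steps. Longest linear sequence: 13 steps (4 → 7 → 9 → 12 → 13 → 14 → 15 → 18 → 19 → 20 → 23 → 25 → 26 → 27); the carvone branch joins at step 4 after one step.

**Step 4 (key step).** The most likely failure is slow bond formation between the fully substituted enol ether carbon and the β-branched enone. This would give time for protodesilylation of 3 and for Friedel–Crafts-type alkylation of the trimethoxyphenyl ring by the titanium-activated enone. Face discrimination at C1 could also erode if an antiperiplanar arrangement competes, and 10 could equilibrate by retro-Michael reaction under KOH before ring closure. Fallback (sets out from 3 and 8, returns at 12): the arene is left out of the annulation and attached afterwards. Cross-metathesis of 8 with allyloxy(tert-butyl)dimethylsilane should give (E)-6-[(tert-butyldimethylsilyl)oxy]hex-4-en-3-one F1. The same TiCl4 addition and KOH closure with 3 should give 1β-{[(tert-butyldimethylsilyl)oxy]methyl}-7-epi-eudesma-4,11-dien-3-one F2. Bu4NF frees 1β-(hydroxymethyl)-7-epi-eudesma-4,11-dien-3-one F3, and I2, PPh3 and imidazole (Appel reaction) give 1β-(iodomethyl)-7-epi-eudesma-4,11-dien-3-one F4. Zinc insertion (Zn, LiCl, THF) gives [(3-oxo-7-epi-eudesma-4,11-dien-1β-yl)methyl]zinc iodide F5. Negishi coupling of F5 with 2-bromo-1,3,5-trimethoxybenzene (Pd(OAc)2, 2-dicyclohexylphosphino-2',6'-dimethoxybiphenyl, THF, 60 °C) should then give 12.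

**Step 6.** The most likely failure is epoxidation at the more substituted C3=C4 bond, which leads to hydroxylation at C4, or attack on the α face, since the dienol ether has two nucleophilic positions and the C4 methyl group biases them only in part. Fallback (sets out from 12, returns at 18): the C6 oxygen is dispensed with. Treatment of 12 with KOt-Bu in t-BuOH/THF and inverse quench into cold aqueous acetic acid (kinetic α-protonation of the extended dienolate, expected from the α face opposite C14 and the arylmethyl group) should give 1β-(2,4,6-trimethoxybenzyl)-4αH-7-epi-eudesma-5,11-dien-3-one F6. Immediate reduction of F6 with NaBH4 in MeOH at −20 °C should give 18.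

**Step 7.** The most likely failure is in the SN2 step. The backside of C6 is flanked by the isopropenyl group on C7 and by the C4 methyl group, so elimination to a 4,6-dienone or recovery of 14 may prevail. Fallback (sets out from 14, returns at 18): hydride is delivered by palladium instead of nitrogen. Acetic formic anhydride and pyridine convert 14 into 6β-formyloxy-1β-(2,4,6-trimethoxybenzyl)-7-epi-eudesma-4,11-dien-3-one F7. With Pd(OAc)2 and n-Bu3P in THF (zerovalent palladium formed in situ), ionisation with inversion puts the metal on the α face, loss of CO2 gives a palladium hydride, and hydride transfer to the more substituted terminus C4 on that face should give F6. F6 is reduced with NaBH4 to 18 as above.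

**Step 12.** The most likely failure is incomplete ring metalation in the presence of the aggregated lithium alkoxide, with slow deprotonation at allylic positions on longer exposure. Fallback (sets out from 20, returns at 25): the order is reversed. Lithiation of 20 (n-BuLi, THF, 0 °C) and quench with DMF give 2,4,6-trimethoxy-3-[(4αH-7-epi-eudesma-5,11-dien-1β-yl)methyl]benzaldehyde F8. Its formyl group is masked in the flask as the α-amino alkoxide with lithium N,N,N'-trimethylethylenediamide, n-BuLi lithiates the last ring position, and addition of 21 followed by aqueous work-up should give 25.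

## Further compounds

F1 | step 4 | (E)-6-[(tert-butyldimethylsilyl)oxy]hex-4-en-3-one | CCC(=O)/C=C/CO[Si](C)(C)C(C)(C)C
F2 | step 4 | 1β-{[(tert-butyldimethylsilyl)oxy]methyl}-7-epi-eudesma-4,11-dien-3-one | C=C(C)[C@@H]1CC2=C(C)C(=O)C[C@@H](CO[Si](C)(C)C(C)(C)C)[C@]2(C)CC1
F3 | step 4 | 1β-(hydroxymethyl)-7-epi-eudesma-4,11-dien-3-one | C=C(C)[C@@H]1CC2=C(C)C(=O)C[C@@H](CO)[C@]2(C)CC1
F4 | step 4 | 1β-(iodomethyl)-7-epi-eudesma-4,11-dien-3-one | C=C(C)[C@@H]1CC2=C(C)C(=O)C[C@@H](CI)[C@]2(C)CC1
F5 | step 4 | [(3-oxo-7-epi-eudesma-4,11-dien-1β-yl)methyl]zinc iodide | C=C(C)[C@@H]1CC2=C(C)C(=O)C[C@@H](C[Zn]I)[C@]2(C)CC1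
F6 | step 6 | 1β-(2,4,6-trimethoxybenzyl)-4αH-7-epi-eudesma-5,11-dien-3-one | C=C(C)[C@@H]1C=C2[C@@H](C)C(=O)C[C@@H](Cc3c(OC)cc(OC)cc3OC)[C@]2(C)CC1
F7 | step 7 | 6β-formyloxy-1β-(2,4,6-trimethoxybenzyl)-7-epi-eudesma-4,11-dien-3-one | C=C(C)[C@@H]1[C@@H](OC=O)C2=C(C)C(=O)C[C@@H](Cc3c(OC)cc(OC)cc3OC)[C@]2(C)CC1
F8 | step 12 | 2,4,6-trimethoxy-3-[(4αH-7-epi-eudesma-5,11-dien-1β-yl)methyl]benzaldehyde | C=C(C)[C@@H]1C=C2[C@@H](C)CC[C@@H](Cc3c(OC)cc(OC)c(C=O)c3OC)[C@]2(C)CC1
A1 | alternative 1 | 4-hydroxy-6-(4-methyl-2-oxopentyl)-3-[(4αH-7-epi-eudesma-5,11-dien-1β-yl)methyl]-2H-pyran-2-one | C=C(C)[C@@H]1C=C2[C@@H](C)CC[C@@H](Cc3c(O)cc(CC(=O)CC(C)C)oc3=O)[C@]2(C)CC1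
A2 | alternative 1 | methyl 9-methyl-3,5,7-trioxo-2-[(4αH-7-epi-eudesma-5,11-dien-1β-yl)methyl]decanoate | C=C(C)[C@@H]1C=C2[C@@H](C)CC[C@@H](CC(C(=O)OC)C(=O)CC(=O)CC(=O)CC(C)C)[C@]2(C)CC1
A3 | alternative 1 | 1-{2,4,6-trihydroxy-3-[(4αH-7-epi-eudesma-5,11-dien-1β-yl)methyl]phenyl}-3-methylbutan-1-one | C=C(C)[C@@H]1C=C2[C@@H](C)CC[C@@H](Cc3c(O)cc(O)c(C(=O)CC(C)C)c3O)[C@]2(C)CC1
A4 | alternative 2 | 7-epi-eudesma-1,4,11-trien-3β-ol | C=C(C)[C@@H]1CC2=C(C)[C@@H](O)C=C[C@]2(C)CC1
A5 | alternative 2 | 1β,2β-methano-7-epi-eudesma-4,11-dien-3β-ol | C=C(C)[C@@H]1CC2=C(C)[C@@H](O)[C@H]3C[C@H]3[C@]2(C)CC1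
A6 | alternative 2 | 1β,2β-methano-7-epi-eudesma-4,11-dien-3-one | C=C(C)[C@@H]1CC2=C(C)C(=O)[C@H]3C[C@H]3[C@]2(C)CC1
A7 | alternative 3 | (3E,6E)-5-[(E)-ethylidene]-2,6-dimethyl-8-(2,4,6-trimethoxyphenyl)octa-3,6-dien-1-yl 2,2-dimethylpropanoate | C/C=C(\C=C\C(C)COC(=O)C(C)(C)C)/C(C)=C/Cc1c(OC)cc(OC)cc1OC
A8 | alternative 3 | acrolein (prop-2-enal) | C=CC=O
A9 | alternative 3 | phenyl vinyl sulfone | C=CS(=O)(=O)c1ccccc1
A10 | alternative 3 | eudesm-5-ene with formyl on C2, phenylsulfonyl on C8, 2,4,6-trimethoxybenzyl on C1 and a 1-(pivaloyloxy)propan-2-yl group on C7 | CC(COC(=O)C(C)(C)C)[C@@H]1C=C2[C@@H](C)CC(C=O)[C@@H](Cc3c(OC)cc(OC)cc3OC)[C@]2(C)CC1S(=O)(=O)c1ccccc1
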